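The earlier runs and the new flask were computed for an exercise.

I had no constants for X or L, just two runs, so I read their columns against each other.

| setting | elm | birch | flask |
|---|---|---|---|
| X | 0.64 M | 1.4 M | 0.95 M |
| L | 0.76 M | 0.76 M | 0.760 M |
| remark | run made earlier | run made earlier |  |
| time |  |  | 30 h |

- elm (time / h: J / %, Z / %): 1.33: 33.2, 29.0; 4.00: 52.8, 46.2; 6.00: 52.7, 46.7; 10.0: 53.2, 46.4; 15.0: 53.2, 45.9; 20.0: 52.8, 46.4; 25.0: 52.8, 46.9
- birch (time / h: J / %, Z / %): 2.00: 21.3, 18.7; 3.00: 27.2, 24.4; 4.00: 29.4, 25.1; 6.00: 29.4, 26.0; 10.0: 29.4, 25.0; 15.0: 29.6, 25.4; 25.0: 28.3, 24.7

(readings scatter by 0.5 percentage points)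

- at the start none of X is in solution
- what has only dissolved of X counts as not reacted
- a reading or a percentage of J counts all its forms, free or not
- the reaction counts as stopped when no species that holds the X changes by six tenths of a point or more over the second half of the time

- at 30 h, what has stopped the reaction, if anything has (for what has run out or reacted, a solid counts together with what of it has only dissolved) (it is still moving / L has run out first / forward and back rates have come level / all of X has reacted)
- the J standing at 30 h, as a percentage of the X charged
- the Z standing at 30 h, as a percentage of the X charged
- amount of J if the flask were left three thousand times as long, in percent of the X charged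

On the last elm row, J and Z added up to 99.7 % of the X charged, with L charged at 119 % of X. On the birch row at 10.0 h they added up to 54.4 %, and L charged there was 54.3 % of X. So I took each X reacted to use one L, whichever product came, with L the limiting reagent in birch.

For the new flask that gave the ceiling 80.0 %, the share of the X charged that the L charged could turn into J and Z.

Then I read J against Z. The J part of the products was 53.4 % on the first elm row and 53.3 % over the last 4 elm rows, so I treated the split as in place from the start. The ceiling times that part gave me J 42.6 % and Z 37.4 %. Both runs were flat by 4.00 h, which is shorter than 30 h, so I expected this flask to be flat by then.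

The forecast stood close to my figures but not on them: L has run out first, J 42.7 %, Z 37.3 %, and J 42.7 % after the long wait. Its ground was “each X reacted takes one L, whichever product forms”.

The flask gave L has run out first, J 42.8 %, Z 37.2 %, and J 42.8 % after the long wait.

    G + L → J (k = 0.00460 /M/s)
    Q ⇌ J, rate k2*(cs2 - [J]) while solid is left; crystals form when [J] > cs2 (solubility = 0.800 M, k = 0.100 /s)
    J ⇌ Z (K = 0.870, k = 0.00880 /s)
    X ⇌ G, rate k4*(cs4 - [G]) while solid is left; crystals form when [G] > cs4 (solubility = 0.130 M, k = 9.60 × 10⁻⁴ /s)

The flask had come to rest. Over the second half of the time nothing moved by more than 0 percentage points, and going on to 300 h changed J by 0 points and Z by 0 points. L stood at 0 % of its charge, and J and Z together made 80.0 % against the ceiling of 80.0 %. The flask also held what the ceiling doesn't show: solid X at 6.32 % and its dissolved form G at 13.7 %, unreacted. To move J by 5 points took L at 0.671 M or 0.849 M.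

A second flask, the same but with L at 0.46 M, had the ceiling 48.4 %, which predicted J 25.8 %. That second flask gave 25.9 %.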